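**Strategy.** The oxolane (O1, C2 with the side chain, C3 = CH2, C4 carbinol, C5 pentyl) is disconnected at C2–C3. Because O1 sits on C2, that carbon can be the β-carbon of a (Z)-β-alkoxyvinyl sulfoxide, and C3, an unsubstituted CH2, can be a primary iodide. A tin-mediated 5-exo radical cyclisation then closes the ring and sets C2 in one operation, the sulfinyl group enforcing the 2,5-trans relationship that the ring itself disfavours. The precursor is an acyclic iodo ether assembled from hexanal by syn-alkoxyallylboration. The sulfinyl group afterwards serves as a latent aldehyde for chelation-controlled attachment of the nonenyl chain, stearoylation and MOM removal.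

Key step: step 7

Remark: allyl methoxymethyl ether (1) is treated as a purchasable reagent; the sense of sulfur control in step 7 and the face selectivity of the borane in step 1 are assigned from the models stated in those steps.

Step 1
Reactants: 1 allyl methoxymethyl ether; 2 hexanal
Product: 5 (3S,4S)-3-(methoxymethoxy)non-1-en-4-ol, via allylborane 3 (not isolated), via borinate ester 4 (not isolated)
Conditions: 1, s-BuLi, THF, −78 °C; (+)-Ipc2BOMe, −78 °C; BF3·OEt2; 2, −78 °C; then NaOH, H2O2, 0 °C → rt
Reagents that add atoms: none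
Why: Brown alkoxyallylboration, in which the (Z)-γ-alkoxyallylborane adds through a chair Zimmerman–Traxler transition state to give the syn 3-alkoxy-4-ol, and the isopinocampheyl groups derived from (−)-α-pinene should direct attack to the Re face of hexanal, setting 3S and 4S (the future ring C4 and C5).

Step 2
Reactants: 5 (3S,4S)-3-(methoxymethoxy)non-1-en-4-ol
Product: 7 (2S,3S)-2-(methoxymethoxy)octane-1,3-diol, via hydroxy aldehyde 6 (not isolated)
Conditions: O3, CH2Cl2/MeOH, −78 °C; then NaBH4, −78 → 0 °C
Reagents that add atoms: ozone, [O-][O+]=O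
Why: Ozonolysis with borohydride work-up should excise the terminal CH2 and leave a primary alcohol on the carbon that becomes ring C3, the α-alkoxy aldehyde being reduced cold before it can epimerise.

Step 3
Reactants: 7 (2S,3S)-2-(methoxymethoxy)octane-1,3-diol
Product: 8 (2R,3S)-1-iodo-2-(methoxymethoxy)octan-3-ol
Conditions: I2, PPh3, imidazole, THF, 0 °C
Reagents that add atoms: iodine, II
Why: Garegg–Samuelsson (Appel-type) iodination, an SN2 displacement of the alkoxyphosphonium ion that is selective for the primary hydroxyl, so the secondary hydroxyl that becomes ring O1 stays free (the descriptor at C2 changes only through CIP ranking).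

Step 4
Reactants: 9 (1R,2S,5R)-menthyl (S)-4-methylbenzenesulfinate; 10 ethynyltrimethylsilane
Product: 12 (S)-trimethyl{[(4-methylphenyl)sulfinyl]ethynyl}silane, via alkynyl Grignard reagent 11 (not isolated)
Conditions: 10, EtMgBr, THF, 0 °C → rt; then 9, toluene, −20 °C
Reagents that add atoms: none
Why: Andersen sulfoxide synthesis, in which the alkynyl Grignard reagent displaces menthoxide at sulfur with inversion and so fixes the sulfur configuration used in the key step.

Step 5
Reactants: 12 (S)-trimethyl{[(4-methylphenyl)sulfinyl]ethynyl}silane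
Product: 13 (R)-1-(ethynylsulfinyl)-4-methylbenzene
Conditions: KF, MeOH/H2O, 0 °C
Reagents that add atoms: none
Why: Fluoride-induced protodesilylation of the alkynylsilane, which leaves sulfur untouched (the descriptor changes from S to R only because the alkynyl group drops below tolyl in CIP ranking).

Step 6
Reactants: 8 (2R,3S)-1-iodo-2-(methoxymethoxy)octan-3-ol; 13 (R)-1-(ethynylsulfinyl)-4-methylbenzene
Product: 14 1-[(R)-{(Z)-2-{[(2R,3S)-1-iodo-2-(methoxymethoxy)octan-3-yl]oxy}ethenyl}sulfinyl]-4-methylbenzene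
Conditions: NaH (0.15 equiv), THF, −40 °C
Reagents that add atoms: none
Why: Base-catalysed oxa-Michael addition of the alkoxide to the alkynyl sulfoxide, where kinetic anti addition across the triple bond should give the (Z)-enol ether and, with only catalytic base in the cold, should outrun oxetane formation from the 1,3-iodohydrin.

Step 7
Reactants: 14 (Z)-β-alkoxyvinyl sulfoxide
Product: 15 (2R,4S,5S)-4-(methoxymethoxy)-2-{[(R)-(4-methylphenyl)sulfinyl]methyl}-5-pentyloxolane
Conditions: Bu3SnH, Et3B, air, toluene (0.02 M), −20 °C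
Reagents that add atoms: none
Why: Et3B/O2 starts a tin radical chain in which Bu3Sn• abstracts iodine to give the primary radical at the future ring C3, which adds to the β-carbon (future C2) of the β-alkoxyvinyl sulfoxide, and the resulting α-sulfinyl radical is reduced by Bu3SnH. The closest known reaction type is the radical cyclisation of β-alkoxyacrylates and β-alkoxyvinyl sulfoxides to oxolanes. The oxolane is closed in the 5-exo-trig mode, which is kinetically favoured and polarity-matched (nucleophilic alkyl radical, acceptor alkene). The new stereocentre C2 is controlled by sulfur: in the (Z)-isomer allylic 1,3-strain should hold the sulfur lone pair in the alkene plane next to the alkoxy oxygen, so the p-tolyl group covers one face and the radical enters anti to it, which for the R sulfoxide gives 2R, trans to the C5 pentyl group. The step needs this facial control to override the usual 2,5-cis preference, and the substrate helps because the cis 4-OMOM and 5-pentyl groups force one pseudoaxial substituent in either chair-like transition state, so the inherent bias is small. The (Z)-geometry set in step 6 is required for the sulfinyl group to exert this control.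

Step 8
Reactants: 15 oxolane sulfoxide
Product: 17 (2R,4S,5S)-4-(methoxymethoxy)-5-pentyloxolane-2-carbaldehyde, via trifluoroacetoxy sulfide 16 (not isolated)
Conditions: TFAA, 2,4,6-collidine, MeCN, 0 °C; then aq. NaHCO3, 0 °C → rt
Reagents that add atoms: trifluoroacetic anhydride, O=C(OC(=O)C(F)(F)F)C(F)(F)F
Why: Pummerer rearrangement, in which O-acylation of the sulfoxide, thionium ion formation and capture by trifluoroacetate give the α-acyloxy sulfide, whose mild hydrolysis should unmask the aldehyde without epimerising ring C2.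

Step 9
Reactants: 17 oxolane-2-carbaldehyde; 18 9-bromonon-1-ene
Product: 20 (1R)-1-[(2R,4S,5S)-4-(methoxymethoxy)-5-pentyloxolan-2-yl]dec-9-en-1-ol, via Grignard reagent 19 (not isolated)
Conditions: 18, Mg, Et2O, reflux; then 17, MgBr2·OEt2, CH2Cl2, −78 °C
Reagents that add atoms: none
Why: Chelation-controlled Grignard addition (Cram chelate), in which magnesium bridges the aldehyde oxygen and ring O1 and the nucleophile enters on the side of the C2 hydrogen, anti to ring C3, which should give the threo (1R) carbinol.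

Step 10
Reactants: 20 carbinol; 21 octadecanoyl chloride
Product: 22 (1R)-1-[(2R,4S,5S)-4-(methoxymethoxy)-5-pentyloxolan-2-yl]dec-9-en-1-yl octadecanoate
Conditions: pyridine, DMAP (cat.), CH2Cl2, 0 °C → rt
Reagents that add atoms: none
Why: DMAP-catalysed acylation of the only free hydroxyl with the acid chloride, which forms the ester with retention at the carbinol carbon.

Step 11
Reactants: 22 MOM-protected ester
Product: 24 (1R)-1-[(2R,4S,5S)-4-hydroxy-5-pentyloxolan-2-yl]dec-9-en-1-yl octadecanoate, via bromomethyl ether 23 (not isolated)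
Conditions: Me2BBr, CH2Cl2, −78 °C; then sat. aq. NaHCO3/THF
Reagents that add atoms: none
Why: Lewis-acid cleavage of the MOM acetal with bromodimethylborane, which attacks the most basic acetal oxygen to give a bromomethyl ether that is hydrolysed on work-up, while the ester, the terminal alkene and the oxolane should be inert at −78 °C and acyl migration to the trans-disposed 4-OH is geometrically excluded.

**Compound list**

1 | allyl methoxymethyl ether, 3-(methoxymethoxy)prop-1-ene | C=CCOCOC | starting material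
2 | hexanal | CCCCCC=O | starting material
3 | [(Z)-3-(methoxymethoxy)allyl]diisopinocampheylborane (Ipc groups from (−)-α-pinene) | COCO/C=C\CB([C@H]1C[C@H]2C[C@@H]([C@@H]1C)C2(C)C)[C@H]1C[C@H]2C[C@@H]([C@@H]1C)C2(C)C | intermediate
4 | (3S,4S)-3-(methoxymethoxy)non-1-en-4-yl diisopinocampheylborinate | C=C[C@H](OCOC)[C@H](CCCCC)OB([C@H]1C[C@H]2C[C@@H]([C@@H]1C)C2(C)C)[C@H]1C[C@H]2C[C@@H]([C@@H]1C)C2(C)C | intermediate
5 | (3S,4S)-3-(methoxymethoxy)non-1-en-4-ol | C=C[C@H](OCOC)[C@H](CCCCC)O | intermediate
6 | (2R,3S)-3-hydroxy-2-(methoxymethoxy)octanal | O=C[C@H](OCOC)[C@H](CCCCC)O | intermediate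
7 | (2S,3S)-2-(methoxymethoxy)octane-1,3-diol | OC[C@H](OCOC)[C@H](CCCCC)O | intermediate
8 | (2R,3S)-1-iodo-2-(methoxymethoxy)octan-3-ol | IC[C@H](OCOC)[C@H](CCCCC)O | intermediate
9 | (1R,2S,5R)-5-methyl-2-(propan-2-yl)cyclohexyl (S)-4-methylbenzenesulfinate | CC(C)[C@@H]1CC[C@@H](C)C[C@H]1O[S@](=O)c1ccc(C)cc1 | starting material
10 | ethynyltrimethylsilane | C#C[Si](C)(C)C | starting material
11 | bromo[(trimethylsilyl)ethynyl]magnesium | C[Si](C)(C)C#C[Mg]Br | intermediate
12 | (S)-trimethyl{[(4-methylphenyl)sulfinyl]ethynyl}silane | C[Si](C)(C)C#C[S@@](=O)c1ccc(C)cc1 | intermediate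
13 | (R)-1-(ethynylsulfinyl)-4-methylbenzene | C#C[S@@](=O)c1ccc(C)cc1 | intermediate
14 | 1-[(R)-{(Z)-2-{[(2R,3S)-1-iodo-2-(methoxymethoxy)octan-3-yl]oxy}ethenyl}sulfinyl]-4-methylbenzene | IC[C@H](OCOC)[C@H](CCCCC)O/C=C\[S@@](=O)c1ccc(C)cc1 | intermediate
15 | (2R,4S,5S)-4-(methoxymethoxy)-2-{[(R)-(4-methylphenyl)sulfinyl]methyl}-5-pentyloxolane | Cc1ccc(cc1)[S@](=O)C[C@H]1C[C@H](OCOC)[C@H](CCCCC)O1 | intermediate
16 | [(2R,4S,5S)-4-(methoxymethoxy)-5-pentyloxolan-2-yl][(4-methylphenyl)sulfanyl]methyl trifluoroacetate (both epimers at the acetal carbon) | Cc1ccc(cc1)SC(OC(=O)C(F)(F)F)[C@H]1C[C@H](OCOC)[C@H](CCCCC)O1 | intermediate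
17 | (2R,4S,5S)-4-(methoxymethoxy)-5-pentyloxolane-2-carbaldehyde | O=C[C@H]1C[C@H](OCOC)[C@H](CCCCC)O1 | intermediate
18 | 9-bromonon-1-ene | C=CCCCCCCCBr | starting material
19 | non-8-en-1-ylmagnesium bromide | C=CCCCCCCC[Mg]Br | intermediate
20 | (1R)-1-[(2R,4S,5S)-4-(methoxymethoxy)-5-pentyloxolan-2-yl]dec-9-en-1-ol | C=CCCCCCCC[C@@H](O)[C@H]1C[C@H](OCOC)[C@H](CCCCC)O1 | intermediate
21 | octadecanoyl chloride | ClC(=O)CCCCCCCCCCCCCCCCC | starting material
22 | (1R)-1-[(2R,4S,5S)-4-(methoxymethoxy)-5-pentyloxolan-2-yl]dec-9-en-1-yl octadecanoate | C=CCCCCCCC[C@@H](OC(=O)CCCCCCCCCCCCCCCCC)[C@H]1C[C@H](OCOC)[C@H](CCCCC)O1 | intermediate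
23 | (1R)-1-[(2R,4S,5S)-4-(bromomethoxy)-5-pentyloxolan-2-yl]dec-9-en-1-yl octadecanoate | C=CCCCCCCC[C@@H](OC(=O)CCCCCCCCCCCCCCCCC)[C@H]1C[C@H](OCBr)[C@H](CCCCC)O1 | intermediate
24 | (1R)-1-[(2R,4S,5S)-4-hydroxy-5-pentyloxolan-2-yl]dec-9-en-1-yl octadecanoate | C=CCCCCCCC[C@@H](OC(=O)CCCCCCCCCCCCCCCCC)[C@H]1C[C@H](O)[C@H](CCCCC)O1 | target

**Count.** Total: 11 steps. Longest linear sequence: 9 steps (1, 2, 3, 6, 7, 8, 9, 10, 11); steps 4 and 5 form the side branch to sulfoxide 13.

**Steps most likely to fail**

1. Step 7. The risk is insufficient facial control by sulfur, so that the radical closes the ring on the other face and the 2,5-cis oxolane forms. The fallback makes the same ring bond by an auxiliary-controlled enolate alkylation; it sets out from 5 and returns at 17. Alcohol 5 is O-alkylated with bromoacetic acid (NaH, THF, 0 °C → rt) to {[(3S,4S)-3-(methoxymethoxy)non-1-en-4-yl]oxy}acetic acid F1. Activation (PivCl, Et3N) and reaction with lithiated (S)-4-benzyloxazolidin-2-one gives the N-glycolyl imide F2. Ozonolysis with NaBH4 quench at −78 °C gives the primary alcohol F3, and I2/PPh3/imidazole the iodide F4. NaN(SiMe3)2 in THF at −78 → −45 °C then closes the ring by 5-exo-tet alkylation of the chelated (Z)-enolate anti to the benzyl group, which should give the 2R oxolane imide F5. LiBH4 removes the auxiliary to give the carbinol F6, and Dess–Martin oxidation returns aldehyde 17.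

2. Step 6. The risks are base-mediated isomerisation of the (Z)-enol ether to the (E)-isomer and intramolecular displacement of iodide by the alkoxide (oxetane formation). The fallback installs the acceptor before the leaving group; it sets out from 7 and returns at 14. Diol 7 is silylated at the primary hydroxyl (TBSCl, imidazole, CH2Cl2, 0 °C) to the silyl ether F7. Conjugate addition to 13 (NaH cat., THF, −40 °C) gives the (Z)-vinyl sulfoxide F8, Bu4NF in THF at 0 °C gives the primary alcohol F9, and I2/PPh3/imidazole converts it into 14.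

3. Step 9. The risks are incomplete chelation, giving poor facial selectivity at the aldehyde, and α-epimerisation of the aldehyde. The fallback sets the carbinol by ketone reduction instead; it sets out from 17 and returns at 20. Grignard addition without additive gives 20 together with its 1S epimer F10. The mixture is oxidised with Dess–Martin periodinane to the ketone F11, and LiBH(s-Bu)3 in THF at −78 °C should reduce it under Felkin–Anh control (ring C–O bond anti to the incoming hydride) to the threo carbinol 20.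

**Further compounds**

F1 | step 7 | {[(3S,4S)-3-(methoxymethoxy)non-1-en-4-yl]oxy}acetic acid | C=C[C@H](OCOC)[C@H](CCCCC)OCC(=O)O
F2 | step 7 | (S)-4-benzyl-3-({[(3S,4S)-3-(methoxymethoxy)non-1-en-4-yl]oxy}acetyl)oxazolidin-2-one | C=C[C@H](OCOC)[C@H](CCCCC)OCC(=O)N1[C@@H](Cc2ccccc2)COC1=O
F3 | step 7 | (S)-4-benzyl-3-({[(2S,3S)-1-hydroxy-2-(methoxymethoxy)octan-3-yl]oxy}acetyl)oxazolidin-2-one | OC[C@H](OCOC)[C@H](CCCCC)OCC(=O)N1[C@@H](Cc2ccccc2)COC1=O
F4 | step 7 | (S)-4-benzyl-3-({[(2R,3S)-1-iodo-2-(methoxymethoxy)octan-3-yl]oxy}acetyl)oxazolidin-2-one | IC[C@H](OCOC)[C@H](CCCCC)OCC(=O)N1[C@@H](Cc2ccccc2)COC1=O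
F5 | step 7 | (S)-4-benzyl-3-[(2R,4S,5S)-4-(methoxymethoxy)-5-pentyloxolane-2-carbonyl]oxazolidin-2-one | O=C([C@H]1C[C@H](OCOC)[C@H](CCCCC)O1)N1[C@@H](Cc2ccccc2)COC1=O
F6 | step 7 | [(2R,4S,5S)-4-(methoxymethoxy)-5-pentyloxolan-2-yl]methanol | OC[C@H]1C[C@H](OCOC)[C@H](CCCCC)O1
F7 | step 6 | (2S,3S)-1-[(tert-butyldimethylsilyl)oxy]-2-(methoxymethoxy)octan-3-ol | CC(C)(C)[Si](C)(C)OC[C@H](OCOC)[C@H](CCCCC)O
F8 | step 6 | tert-butyl{[(2S,3S)-2-(methoxymethoxy)-3-({(Z)-2-[(R)-(4-methylphenyl)sulfinyl]ethenyl}oxy)octyl]oxy}dimethylsilane | CC(C)(C)[Si](C)(C)OC[C@H](OCOC)[C@H](CCCCC)O/C=C\[S@@](=O)c1ccc(C)cc1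
F9 | step 6 | (2S,3S)-2-(methoxymethoxy)-3-({(Z)-2-[(R)-(4-methylphenyl)sulfinyl]ethenyl}oxy)octan-1-ol | OC[C@H](OCOC)[C@H](CCCCC)O/C=C\[S@@](=O)c1ccc(C)cc1
F10 | step 9 | (1S)-1-[(2R,4S,5S)-4-(methoxymethoxy)-5-pentyloxolan-2-yl]dec-9-en-1-ol | C=CCCCCCCC[C@H](O)[C@H]1C[C@H](OCOC)[C@H](CCCCC)O1
F11 | step 9 | 1-[(2R,4S,5S)-4-(methoxymethoxy)-5-pentyloxolan-2-yl]dec-9-en-1-one | C=CCCCCCCCC(=O)[C@H]1C[C@H](OCOC)[C@H](CCCCC)O1
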